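Everything rests on cutting ring B, the butenolide, at its carbonyl carbon. C2 is flanked by C3, which carries the dihydrobenzofuran bicycle, and by the ring oxygen O1 on the ylidene carbon C5, so C2 can enter as carbon monoxide between a vinyl iodide and a ketone-derived dienol oxygen. One palladium-catalysed operation forms C3–C2 and C2–O1, closes ring B and sets the Z exocyclic alkene. Its precursor is a (Z)-β-iodo cross-conjugated dienone: iodine on the carbon bearing the loliolide-derived bicycle and cis to the ketone, whose other arm is an E β-methyl enone ending in CH2CH2OTBS. Ring A is joined afterwards by Julia–Kocienski olefination.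

Key step: step 9

Remark: the bicycle carries primed benzofuran locants (O1′, C2′, C3′, C3a′, C4′–C7′, C7a′) and ring B plain furanone locants (O1, C2–C5); TBS = tert-butyldimethylsilyl, "Bic" = (2R,6S,7aR)-6-(TBS-oxy)-4,4,7a-trimethyl-2,4,5,6,7,7a-hexahydrobenzofuran-2-yl (C2′ substituent trans to the C7a′ methyl), "RingA" = (4R)-4-(TBS-oxy)-2,6,6-trimethylcyclohex-1-en-1-yl; the C2′ epimers of 3 and 4 are assumed to converge through one oxocarbenium ion.

Step 1
Reactants: 1 (−)-loliolide
Product: 2 (6S,7aR)-6-(TBS-oxy)-4,4,7a-trimethyl-5,6,7,7a-tetrahydrobenzofuran-2(4H)-one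
Conditions: TBSOTf, 2,6-lutidine, CH2Cl2, 0 °C
Reagents that add atoms: tert-butyldimethylsilyl triflate, CC(C)(C)[Si](C)(C)OS(=O)(=O)C(F)(F)F
Why: Silyl ether formation, with the reactive triflate chosen because the hydroxyl is axial and syn to two axial methyl groups; the lactone and both stereocentres are untouched.

Step 2
Reactants: 2 loliolide TBS ether
Product: 4 (6S,7aR)-6-(TBS-oxy)-4,4,7a-trimethyl-2,4,5,6,7,7a-hexahydrobenzofuran-2-yl acetate (both C2′ epimers), via aluminium lactolate 3 (not isolated)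
Conditions: i-Bu2AlH, CH2Cl2, −78 °C; then pyridine, DMAP, Ac2O, −78 → 0 °C
Reagents that add atoms: acetic anhydride, CC(=O)OC(C)=O
Why: At −78 °C i-Bu2AlH adds once to the lactone carbonyl and the tetrahedral aluminium lactolate is acetylated in the same flask (reductive acetylation), so the labile allylic lactol is never handled; the new acetal centre forms as a mixture that is erased in step 3.

Step 3
Reactants: 4 lactol acetate; 5 tributyl(trimethylsilylethynyl)stannane
Product: 6 (2R,6S,7aR)-6-(TBS-oxy)-4,4,7a-trimethyl-2-[(trimethylsilyl)ethynyl]-2,4,5,6,7,7a-hexahydrobenzofuran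
Conditions: BF3·OEt2, CH2Cl2, −78 → −40 °C
Reagents that add atoms: none
Why: BF3·OEt2 ionises the allylic acetal acetate to a 2,5-dihydrofuranyl oxocarbenium ion that the alkynylstannane captures at C2′ (Lewis-acid alkynylation of a cyclic oxocarbenium ion, as in C-glycoside synthesis; C3a′ is shut off by two quaternary neighbours), and the new C2′ centre should form mainly by attack anti to the axial C7a′ methyl group, which leans over the ring more than C7′ does, the minor 2′S epimer being a diastereomer removable by chromatography.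

Step 4
Reactants: 6 silylalkyne
Product: 7 (2R,6S,7aR)-6-(TBS-oxy)-2-ethynyl-4,4,7a-trimethyl-2,4,5,6,7,7a-hexahydrobenzofuran
Conditions: K2CO3, MeOH, rt
Reagents that add atoms: none
Why: Methoxide-mediated protodesilylation removes only the alkynyl silicon group and leaves the silyl ether and the C2′ centre alone.

Step 5
Reactants: 8 tert-butyl(but-3-yn-1-yloxy)dimethylsilane
Product: 10 methyl (E)-5-(TBS-oxy)-3-methylpent-2-enoate, via alkenylalane 9 (not isolated)
Conditions: AlMe3, Cp2ZrCl2 (25 mol %), CH2Cl2, 0 °C → rt; then ClCO2Me, 0 °C → rt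
Reagents that add atoms: trimethylaluminium, C[Al](C)C; methyl chloroformate, COC(=O)Cl
Why: Zirconium-catalysed methylalumination (Negishi carboalumination) adds methyl and aluminium syn with aluminium on the terminal carbon, and the alkenylalane is acylated by the chloroformate with retention, which fixes the E trisubstituted alkene.

Step 6
Reactants: 10 methyl enoate
Product: 11 (E)-5-(TBS-oxy)-N-methoxy-N,3-dimethylpent-2-enamide
Conditions: MeNHOMe·HCl, i-PrMgCl, THF, −20 → 0 °C
Reagents that add atoms: N,O-dimethylhydroxylamine hydrochloride, CNOC.Cl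
Why: The chloromagnesium amide of N,O-dimethylhydroxylamine converts the ester into the Weinreb amide without touching the enoate double bond or the silyl ether.

Step 7
Reactants: 7 terminal alkyne; 11 Weinreb amide
Product: 13 (E)-1-Bic-7-(TBS-oxy)-5-methylhept-4-en-1-yn-3-one, via lithium acetylide 12 (not isolated)
Conditions: n-BuLi, THF, −78 °C; then 11, −78 → 0 °C; cold aq. NH4Cl
Reagents that add atoms: none
Why: The lithium acetylide adds once to the Weinreb amide because the chelated tetrahedral intermediate survives until the quench (Weinreb ketone synthesis), and the alkyne C–H is far more acidic than C2′–H, so the stereocentre is safe.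

Step 8
Reactants: 13 enynone
Product: 14 (1Z,4E)-1-Bic-1-iodo-7-(TBS-oxy)-5-methylhepta-1,4-dien-3-one
Conditions: NaI, AcOH, rt, dark
Reagents that add atoms: sodium iodide, [Na+].[I-]
Why: Iodide adds in conjugate fashion to the ynone, which is far more electrophilic than the β,β-disubstituted enone, and the allenolate is protonated anti to iodine, so the (Z)-β-iodoenone with iodine cis to the ketone results (hydroiodination with NaI/AcOH).

Step 9
Reactants: 14 (Z)-β-iodo dienone; 15 carbon monoxide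
Product: 16 (5Z)-3-Bic-5-[(2E)-4-(TBS-oxy)-2-methylbut-2-en-1-ylidene]furan-2(5H)-one
Conditions: Pd(PPh3)4 (10 mol %), CO (1 atm), Et3N, MeCN, 50 °C
Reagents that add atoms: none
Why: Proposed new method: zerovalent palladium should insert into the C–I bond with retention, CO insertion gives an acylpalladium iodide held cis to the ketone, the ketone oxygen closes ring B on the acyl carbon (5-exo-trig) and Et3N takes a proton from the γ-methylene of the enone arm, which forms the C3–C2 and C2–O1 bonds and returns zerovalent palladium. The closest known reaction is the palladium-catalysed carbonylative lactonisation of (Z)-β-iodoenones bearing α′ hydrogens to (Z)-γ-ylidenebutenolides; loss of the proton one vinylogous position further out, from a cross-conjugated dienone, is the untested element. No stereocentre is created and C2′ should stay untouched, since it sits on C3 next to the lactone carbonyl where little positive charge develops and its hydrogen is shielded by the bicycle. Oxygen rather than carbon acylation is secured by the cis iodine–ketone geometry, which lets only the oxygen reach the acyl carbon through a five-membered transition state. Proton loss must occur from the CH2 next to CH2OTBS and not from the C-methyl group: it leads to the more substituted, linearly conjugated triene, the preference that also governs equilibrating deconjugation of β-methyl enones, and it is helped by the inductive pull of the silyloxy group. The C5 ylidene should be Z because the E isomer would press the dienyl arm against C4–H, and the new trisubstituted alkene E because that keeps CH2OTBS away from the ylidene CH.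

Step 10
Reactants: 16 bis-silylated ylidenebutenolide
Product: 17 (5Z)-3-Bic-5-[(2E)-4-hydroxy-2-methylbut-2-en-1-ylidene]furan-2(5H)-one
Conditions: HF·pyridine, pyridine, THF, 0 °C
Reagents that add atoms: none
Why: Buffered HF·pyridine should cleave the unhindered primary allylic TBS ether much faster than the axial secondary one, whose two neighbouring methylenes each adjoin a quaternary carbon (rate-selective desilylation).

Step 11
Reactants: 17 allylic alcohol
Product: 18 (2E)-4-[(2Z)-4-Bic-5-oxofuran-2(5H)-ylidene]-3-methylbut-2-enal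
Conditions: MnO2, CH2Cl2, rt
Reagents that add atoms: none
Why: MnO2 oxidises the allylic alcohol chemoselectively to the dienal under neutral conditions that leave the enol lactone, the silyl ether and the alkene geometries intact.

Step 12
Reactants: 19 (4R,6R)-actinol
Product: 20 (4R,6R)-4-(TBS-oxy)-2,2,6-trimethylcyclohexan-1-one
Conditions: TBSCl, imidazole, DMF, rt
Reagents that add atoms: tert-butyldimethylsilyl chloride, CC(C)(C)[Si](C)(C)Cl
Why: Standard silylation of the unhindered secondary hydroxyl; the ketone and both stereocentres are unaffected.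

Step 13
Reactants: 20 silylated actinol
Product: 22 RingA triflate, (4R)-4-(TBS-oxy)-2,6,6-trimethylcyclohex-1-en-1-yl trifluoromethanesulfonate, via lithium enolate 21 (not isolated)
Conditions: LiN(i-Pr)2, THF, −78 → 0 °C; then PhNTf2, 0 °C → rt
Reagents that add atoms: N-phenylbis(trifluoromethanesulfonimide), O=S(=O)(N(c1ccccc1)S(=O)(=O)C(F)(F)F)C(F)(F)F
Why: The ketone can enolise only towards C6, so one enolate forms and is triflated on oxygen (enol triflate formation); the C6 centre is deliberately destroyed while C4 stays R.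

Step 14
Reactants: 22 RingA triflate; 23 (E)-3-methylpent-2-en-4-yn-1-ol
Product: 24 (E)-3-methyl-5-RingA-pent-2-en-4-yn-1-ol
Conditions: Pd(PPh3)4 (5 mol %), CuI (10 mol %), i-Pr2NH, DMF, rt
Reagents that add atoms: none
Why: Sonogashira coupling of the vinyl triflate with the terminal alkyne joins ring A to the enyne, and the E alkene of 23 is carried through unchanged.

Step 15
Reactants: 24 enynol
Product: 26 ethyl (2E,4E)-5-methyl-7-RingA-hepta-2,4-dien-6-ynoate, via enynal 25 (not isolated)
Conditions: MnO2, Ph3P=CHCO2Et, CH2Cl2, rt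
Reagents that add atoms: ethyl (triphenylphosphoranylidene)acetate, CCOC(=O)C=P(c1ccccc1)(c1ccccc1)c1ccccc1
Why: MnO2 oxidises the allylic alcohol and the stabilised ylide traps the enynal as it forms (tandem oxidation–Wittig olefination), a stabilised ylide giving the E enoate.

Step 16
Reactants: 26 dienynoate
Product: 27 (2E,4E)-5-methyl-7-RingA-hepta-2,4-dien-6-yn-1-ol
Conditions: i-Bu2AlH, CH2Cl2, −78 °C
Reagents that add atoms: none
Why: i-Bu2AlH reduces the conjugated ester to the allylic alcohol by 1,2-addition and does not touch the enyne or the silyl ether.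

Step 17
Reactants: 27 dienynol
Product: 28 5-{[(2E,4E)-5-methyl-7-RingA-hepta-2,4-dien-6-yn-1-yl]sulfanyl}-1-phenyl-1H-tetrazole
Conditions: 1-phenyl-1H-tetrazole-5-thiol, PPh3, DIAD, THF, 0 °C
Reagents that add atoms: 1-phenyl-1H-tetrazole-5-thiol, Sc1nnnn1-c1ccccc1
Why: Mitsunobu thioetherification of the primary dienylic alcohol with the acidic tetrazole thiol proceeds by direct SN2 displacement.

Step 18
Reactants: 28 tetrazolyl sulfide
Product: 29 5-{[(2E,4E)-5-methyl-7-RingA-hepta-2,4-dien-6-yn-1-yl]sulfonyl}-1-phenyl-1H-tetrazole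
Conditions: (NH4)6Mo7O24·4H2O (10 mol %), 30% aq. H2O2, EtOH, 0 °C → rt
Reagents that add atoms: hydrogen peroxide, OO
Why: Molybdate-catalysed peroxide oxidation takes the sulfide to the sulfone under conditions that are standard for allylic tetrazolyl sulfides and too mild to epoxidise the conjugated enyne or the hindered ring alkene.

Step 19
Reactants: 29 tetrazolyl sulfone; 18 dienal
Product: 31 (5Z)-3-Bic-5-[(2E,4E,6E,8E)-2,9-dimethyl-11-RingA-undeca-2,4,6,8-tetraen-10-yn-1-ylidene]furan-2(5H)-one, via metalated sulfone 30 (not isolated)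
Conditions: KN(SiMe3)2, DME, −78 °C; then 18, −78 → −40 °C
Reagents that add atoms: none
Why: Julia–Kocienski olefination, in which the metalated tetrazolyl sulfone adds to the aldehyde and Smiles rearrangement with loss of SO2 and the tetrazolone gives the new C=C, for which the phenyltetrazolyl sulfone with potassium in DME should favour E; no stereocentre is affected.

Step 20
Reactants: 31 bis-silyl ether
Product: 32 target, (5Z)-3-[(2R,6S,7aR)-6-hydroxy-4,4,7a-trimethyl-2,4,5,6,7,7a-hexahydrobenzofuran-2-yl]-5-{(2E,4E,6E,8E)-11-[(4R)-4-hydroxy-2,6,6-trimethylcyclohex-1-en-1-yl]-2,9-dimethylundeca-2,4,6,8-tetraen-10-yn-1-ylidene}furan-2(5H)-one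
Conditions: HF·pyridine, pyridine, THF, 0 °C → rt
Reagents that add atoms: none
Why: Buffered fluoride cleaves the two secondary TBS ethers under conditions mild enough for the polyene, the enol lactone and the allylic ether of the bicycle, so the target should emerge with all stereocentres and alkene geometries as set.

Compound list
1 | (−)-loliolide, (6S,7aR)-6-hydroxy-4,4,7a-trimethyl-5,6,7,7a-tetrahydrobenzofuran-2(4H)-one | O=C1C=C2C(C)(C)C[C@H](O)C[C@@]2(C)O1 | starting material
2 | (6S,7aR)-6-(TBS-oxy)-4,4,7a-trimethyl-5,6,7,7a-tetrahydrobenzofuran-2(4H)-one | O=C1C=C2C(C)(C)C[C@H](O[Si](C)(C)C(C)(C)C)C[C@@]2(C)O1 | intermediate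
3 | diisobutylaluminium lactolate of 2 (O-aluminated C2′ hemiacetal, both C2′ epimers) | CC(C)C[Al](CC(C)C)OC1C=C2C(C)(C)C[C@H](O[Si](C)(C)C(C)(C)C)C[C@@]2(C)O1 | intermediate
4 | (6S,7aR)-6-(TBS-oxy)-4,4,7a-trimethyl-2,4,5,6,7,7a-hexahydrobenzofuran-2-yl acetate (both C2′ epimers) | CC(=O)OC1C=C2C(C)(C)C[C@H](O[Si](C)(C)C(C)(C)C)C[C@@]2(C)O1 | intermediate
5 | tributyl(trimethylsilylethynyl)stannane | CCCC[Sn](CCCC)(CCCC)C#C[Si](C)(C)C | starting material
6 | (2R,6S,7aR)-6-(TBS-oxy)-4,4,7a-trimethyl-2-[(trimethylsilyl)ethynyl]-2,4,5,6,7,7a-hexahydrobenzofuran | C[Si](C)(C)C#C[C@H]1C=C2C(C)(C)C[C@H](O[Si](C)(C)C(C)(C)C)C[C@@]2(C)O1 | intermediate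
7 | (2R,6S,7aR)-6-(TBS-oxy)-2-ethynyl-4,4,7a-trimethyl-2,4,5,6,7,7a-hexahydrobenzofuran | C#C[C@H]1C=C2C(C)(C)C[C@H](O[Si](C)(C)C(C)(C)C)C[C@@]2(C)O1 | intermediate
8 | tert-butyl(but-3-yn-1-yloxy)dimethylsilane | C#CCCO[Si](C)(C)C(C)(C)C | starting material
9 | dimethyl[(E)-4-(TBS-oxy)-2-methylbut-1-en-1-yl]alane | C[Al](C)/C=C(\C)CCO[Si](C)(C)C(C)(C)C | intermediate
10 | methyl (E)-5-(TBS-oxy)-3-methylpent-2-enoate | COC(=O)/C=C(\C)CCO[Si](C)(C)C(C)(C)C | intermediate
11 | (E)-5-(TBS-oxy)-N-methoxy-N,3-dimethylpent-2-enamide | CON(C)C(=O)/C=C(\C)CCO[Si](C)(C)C(C)(C)C | intermediate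
12 | lithium acetylide of 7 | [Li]C#C[C@H]1C=C2C(C)(C)C[C@H](O[Si](C)(C)C(C)(C)C)C[C@@]2(C)O1 | intermediate
13 | (E)-1-Bic-7-(TBS-oxy)-5-methylhept-4-en-1-yn-3-one | CC(C)(C)[Si](C)(C)OCC/C(C)=C/C(=O)C#C[C@H]1C=C2C(C)(C)C[C@H](O[Si](C)(C)C(C)(C)C)C[C@@]2(C)O1 | intermediate
14 | (1Z,4E)-1-Bic-1-iodo-7-(TBS-oxy)-5-methylhepta-1,4-dien-3-one | CC(C)(C)[Si](C)(C)OCC/C(C)=C/C(=O)/C=C(\I)[C@H]1C=C2C(C)(C)C[C@H](O[Si](C)(C)C(C)(C)C)C[C@@]2(C)O1 | intermediate
15 | carbon monoxide | [C-]#[O+] | starting material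
16 | (5Z)-3-Bic-5-[(2E)-4-(TBS-oxy)-2-methylbut-2-en-1-ylidene]furan-2(5H)-one | CC(C)(C)[Si](C)(C)OC/C=C(C)/C=C1/C=C([C@H]2C=C3C(C)(C)C[C@H](O[Si](C)(C)C(C)(C)C)C[C@@]3(C)O2)C(=O)O1 | intermediate
17 | (5Z)-3-Bic-5-[(2E)-4-hydroxy-2-methylbut-2-en-1-ylidene]furan-2(5H)-one | OC/C=C(C)/C=C1/C=C([C@H]2C=C3C(C)(C)C[C@H](O[Si](C)(C)C(C)(C)C)C[C@@]3(C)O2)C(=O)O1 | intermediate
18 | (2E)-4-[(2Z)-4-Bic-5-oxofuran-2(5H)-ylidene]-3-methylbut-2-enal | O=C/C=C(C)/C=C1/C=C([C@H]2C=C3C(C)(C)C[C@H](O[Si](C)(C)C(C)(C)C)C[C@@]3(C)O2)C(=O)O1 | intermediate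
19 | (4R,6R)-actinol, (4R,6R)-4-hydroxy-2,2,6-trimethylcyclohexan-1-one | C[C@H]1C(=O)C(C)(C)C[C@H](O)C1 | starting material
20 | (4R,6R)-4-(TBS-oxy)-2,2,6-trimethylcyclohexan-1-one | C[C@H]1C(=O)C(C)(C)C[C@H](O[Si](C)(C)C(C)(C)C)C1 | intermediate
21 | lithium enolate of 20 | CC1=C(O[Li])C(C)(C)C[C@H](O[Si](C)(C)C(C)(C)C)C1 | intermediate
22 | (4R)-4-(TBS-oxy)-2,6,6-trimethylcyclohex-1-en-1-yl trifluoromethanesulfonate | CC1=C(OS(=O)(=O)C(F)(F)F)C(C)(C)C[C@H](O[Si](C)(C)C(C)(C)C)C1 | intermediate
23 | (E)-3-methylpent-2-en-4-yn-1-ol | C#C/C(C)=C/CO | starting material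
24 | (E)-3-methyl-5-RingA-pent-2-en-4-yn-1-ol | CC1=C(C#C/C(C)=C/CO)C(C)(C)C[C@H](O[Si](C)(C)C(C)(C)C)C1 | intermediate
25 | (E)-3-methyl-5-RingA-pent-2-en-4-ynal | CC1=C(C#C/C(C)=C/C=O)C(C)(C)C[C@H](O[Si](C)(C)C(C)(C)C)C1 | intermediate
26 | ethyl (2E,4E)-5-methyl-7-RingA-hepta-2,4-dien-6-ynoate | CC1=C(C#C/C(C)=C/C=C/C(=O)OCC)C(C)(C)C[C@H](O[Si](C)(C)C(C)(C)C)C1 | intermediate
27 | (2E,4E)-5-methyl-7-RingA-hepta-2,4-dien-6-yn-1-ol | CC1=C(C#C/C(C)=C/C=C/CO)C(C)(C)C[C@H](O[Si](C)(C)C(C)(C)C)C1 | intermediate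
28 | 5-{[(2E,4E)-5-methyl-7-RingA-hepta-2,4-dien-6-yn-1-yl]sulfanyl}-1-phenyl-1H-tetrazole | CC1=C(C#C/C(C)=C/C=C/CSc2nnnn2-c2ccccc2)C(C)(C)C[C@H](O[Si](C)(C)C(C)(C)C)C1 | intermediate
29 | 5-{[(2E,4E)-5-methyl-7-RingA-hepta-2,4-dien-6-yn-1-yl]sulfonyl}-1-phenyl-1H-tetrazole | CC1=C(C#C/C(C)=C/C=C/CS(=O)(=O)c2nnnn2-c2ccccc2)C(C)(C)C[C@H](O[Si](C)(C)C(C)(C)C)C1 | intermediate
30 | potassium α-sulfonyl carbanion of 29 | CC1=C(C#C/C(C)=C/C=C/C([K])S(=O)(=O)c2nnnn2-c2ccccc2)C(C)(C)C[C@H](O[Si](C)(C)C(C)(C)C)C1 | intermediate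
31 | bis-TBS ether of the target, (5Z)-3-Bic-5-[(2E,4E,6E,8E)-2,9-dimethyl-11-RingA-undeca-2,4,6,8-tetraen-10-yn-1-ylidene]furan-2(5H)-one | CC1=C(C#C/C(C)=C/C=C/C=C/C=C(C)/C=C2/C=C([C@H]3C=C4C(C)(C)C[C@H](O[Si](C)(C)C(C)(C)C)C[C@@]4(C)O3)C(=O)O2)C(C)(C)C[C@H](O[Si](C)(C)C(C)(C)C)C1 | intermediate
32 | target CNP0300047.2 (name as in step 20) | CC1=C(C#C/C(C)=C/C=C/C=C/C=C(C)/C=C2/C=C([C@H]3C=C4C(C)(C)C[C@H](O)C[C@@]4(C)O3)C(=O)O2)C(C)(C)C[C@H](O)C1 | target

Total step count: 20. Longest linear sequence: 11 steps (steps 1–4, 7–11, 19 and 20, from 1).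

Steps most likely to fail

1. Step 9 (Proposed new method). The proton may be lost from the C-methyl group or from C2′–H instead of the γ-methylene, which would give constitutional isomers of 16; the new trisubstituted alkene may form as an E/Z mixture; or the furanonyl–palladium intermediate may be reduced or dimerise before a proton is lost. The fallback uses known reactions only, sets out from 7 and comes back at 16. The lithium acetylide of 7 is trapped with ClCO2Me to give the propiolate ester F1. NaI/AcOH adds HI to give the (Z)-β-iodo acrylate F2, and i-Bu2AlH reduces it to the (Z)-3-iodo allylic alcohol F3. The established palladium-catalysed carbonylative lactonisation of such iodo allylic alcohols (Pd(PPh3)4, CO, Et3N) gives the 3-substituted butenolide F4. TBSOTf/Et3N turns it into the 2-silyloxyfuran F5, which adds in a vinylogous Mukaiyama aldol reaction (BF3·OEt2, −78 °C) to the enal F6, itself made by Wittig reaction of (tert-butyldimethylsilyloxy)acetaldehyde with 2-(triphenylphosphoranylidene)propanal. The resulting aldol adduct F7 is dehydrated through its mesylate (MsCl, Et3N, then DBU) to the (Z)-ylidenebutenolide 16.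

2. Step 3. Facial selectivity at the oxocarbenium ion may be poor, because the two faces differ only by a methyl group against a ring methylene at C7a′, so much material could be lost as the 2′S epimer. The fallback replaces substrate control by reagent control, sets out from 2 and comes back at 6. Lithium trimethylsilylacetylide (from trimethylsilylacetylene and n-BuLi) adds once to the lactone to give the ring-opened hydroxy ynone F8, which equilibrates with its cyclic hemiketal. Asymmetric transfer hydrogenation with RuCl(p-cymene)(TsDPEN) in HCO2H/Et3N, with the ligand enantiomer chosen to deliver the S carbinol, gives the diol F9. Mitsunobu cyclodehydration (PPh3, DIAD) then lets the tertiary hydroxyl displace the activated secondary one with inversion, closing the dihydrofuran as 6.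

3. Step 19. E selectivity may be low for this conjugated sulfone and enal pair, and the carbanion may instead deprotonate the γ-methyl group of the push–pull enal or attack the enol lactone. The fallback forms a different bond by cross-coupling, sets out from 18 and 24 and comes back at 31. Takai iodo-olefination (CrCl2, CHI3, THF) converts 18 into the (E)-dienyl iodide F10. Compound 24 is oxidised with MnO2 alone to the enynal 25, here isolated, and chromium-mediated stannyl olefination (CrCl2, Bu3SnCHBr2, LiI) converts it into the (E)-dienynyl stannane F11. Stille coupling (Pd2(dba)3, AsPh3, DMF, rt) joins the two sp2 carbons with retention of both geometries to give 31.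

Further compounds
F1 | step 9 | methyl 3-Bic-prop-2-ynoate | COC(=O)C#C[C@H]1C=C2C(C)(C)C[C@H](O[Si](C)(C)C(C)(C)C)C[C@@]2(C)O1
F2 | step 9 | methyl (Z)-3-Bic-3-iodoprop-2-enoate | COC(=O)/C=C(\I)[C@H]1C=C2C(C)(C)C[C@H](O[Si](C)(C)C(C)(C)C)C[C@@]2(C)O1
F3 | step 9 | (Z)-3-Bic-3-iodoprop-2-en-1-ol | OC/C=C(\I)[C@H]1C=C2C(C)(C)C[C@H](O[Si](C)(C)C(C)(C)C)C[C@@]2(C)O1
F4 | step 9 | 3-Bic-furan-2(5H)-one | O=C1OCC=C1[C@H]1C=C2C(C)(C)C[C@H](O[Si](C)(C)C(C)(C)C)C[C@@]2(C)O1
F5 | step 9 | 3-Bic-2-(TBS-oxy)furan | CC(C)(C)[Si](C)(C)Oc1occc1[C@H]1C=C2C(C)(C)C[C@H](O[Si](C)(C)C(C)(C)C)C[C@@]2(C)O1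
F6 | step 9 | (E)-4-(TBS-oxy)-2-methylbut-2-enal | O=C/C(C)=C/CO[Si](C)(C)C(C)(C)C
F7 | step 9 | 3-Bic-5-[(E)-1-hydroxy-4-(TBS-oxy)-2-methylbut-2-en-1-yl]furan-2(5H)-one (mixture at the two new centres) | OC(/C(C)=C/CO[Si](C)(C)C(C)(C)C)C1OC(=O)C([C@H]2C=C3C(C)(C)C[C@H](O[Si](C)(C)C(C)(C)C)C[C@@]3(C)O2)=C1
F8 | step 3 | (Z)-1-[(4S,6R)-4-(TBS-oxy)-6-hydroxy-2,2,6-trimethylcyclohexylidene]-4-(trimethylsilyl)but-3-yn-2-one | C[Si](C)(C)C#CC(=O)/C=C1/C(C)(C)C[C@H](O[Si](C)(C)C(C)(C)C)C[C@@]1(C)O
F9 | step 3 | (S,Z)-1-[(4S,6R)-4-(TBS-oxy)-6-hydroxy-2,2,6-trimethylcyclohexylidene]-4-(trimethylsilyl)but-3-yn-2-ol | C[Si](C)(C)C#C[C@@H](O)/C=C1/C(C)(C)C[C@H](O[Si](C)(C)C(C)(C)C)C[C@@]1(C)O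
F10 | step 19 | (5Z)-3-Bic-5-[(2E,4E)-5-iodo-2-methylpenta-2,4-dien-1-ylidene]furan-2(5H)-one | I/C=C/C=C(C)/C=C1/C=C([C@H]2C=C3C(C)(C)C[C@H](O[Si](C)(C)C(C)(C)C)C[C@@]3(C)O2)C(=O)O1
F11 | step 19 | tributyl[(1E,3E)-4-methyl-6-RingA-hexa-1,3-dien-5-yn-1-yl]stannane | CC1=C(C#C/C(C)=C/C=C/[Sn](CCCC)(CCCC)CCCC)C(C)(C)C[C@H](O[Si](C)(C)C(C)(C)C)C1
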